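The numbers in the tables are simulated for an exercise; scatter was added.

If each catalyst makes target at a steady pace as long as it holds starting material, a flask of this kind can be read from one number.

| setting | dawn | winter | flask |
|---|---|---|---|
| starting material | 1.5 M (in portions, 4) | 1.5 M (in portions, 4) | 1.5 M (in portions, 4) |
| gas | 200 mM (held) | 200 mM (held) | 200 mM (held) |
| free catalyst | 220 mM | 150 mM | 220 mM |
| remark | the very flask that is asked about, followed so far; portions every 2.0 min | run made earlier; portions every 2.0 min | the portions of starting material follow each other after 2.0 min, the first at the start |
| time |  |  | 10 min |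

- dawn (time / min: target / %, starting material / %): 0.417: 1, 9; 0.833: 6, 8; 1.33: 8, 0; 2.50: 16, 16; 5.00: 41, 23
- winter (time / min: target / %, starting material / %): 0.833: 6, 10; 2.50: 12, 28; 5.00: 29, 41; 8.00: 45, 49; 10.0: 58, 33

(each reading ± 2 percentage points)

* amount of target in percent of the starting material charged, at 30 s, 2.5 min and 10 min

- at the start none of the gas is in solution

In the dawn run, the first portion of 25.0% of the charge shows 9% starting material and 1% target at 0.417 min. The gap of 15.0% stands close to the catalyst charge, 14.7% of the starting material, so starting material appears to bind to catalyst almost at once, one to one. The winter run climbs from 12% at 2.50 min to 58% at 10.0 min, and that slope, taken per catalyst charged, gives as a reading the turnover rate 0.613 min⁻¹: target made per minute by each catalyst.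

The dawn flask differs from the winter run in its catalyst, so my own reckoning multiplies the winter reading at 2.5 min by 1.47, which gives 17.6%. That multiplication also carries the winter scatter up to 2.9 percentage points. The turnover rate then adds 67.5% up to 10 min, for 85.1% in all. This stands beside the mark of 85.3%, the charge less what the catalyst can hold, at which the subtraction leaves no free starting material, so the figure is best taken as an upper one. At 30 s, interpolating the dawn readings gives 2.00%.

The forecast gives 2.5%, 18% and 83%, the last “with saturation only just ending”.

The flask gives 1.60%, 17.4% and 82.8%.

    starting material + free catalyst ⇌ catalyst intermediate A (K = 0.889 M⁻¹, k = 2.35 M⁻¹ s⁻¹)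
    gas ⇌ reagent, rate k2*(csat - [reagent]) (kL = 0.150 s⁻¹)
    catalyst intermediate A → catalyst intermediate B (k = 4.96 s⁻¹)
    reagent + catalyst intermediate B → catalyst intermediate C (k = 0.289 M⁻¹ s⁻¹)
    catalyst intermediate C → free catalyst + target (k = 0.0126 s⁻¹)

In the flask at 5.00 min, catalyst intermediate C releases target with 0.756 min⁻¹, the rate-limiting step, while catalyst intermediate B takes up reagent at 0.185 M with 3.21 min⁻¹, and catalyst intermediate C is the resting state, with 79.2% of the catalyst against 18.6% in catalyst intermediate B. Beside the turnover rate of 0.613 min⁻¹ read from the winter run, the flask's own climb from 2.5 min to 10 min, taken per catalyst charged, comes to 0.595 min⁻¹.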